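(The data are simulated on assumed constants; scatter was added.)

Sunday's run had 11 % of its X left at 50.0 h, and that reading, taken with its loading of E, is where I start.

| flask | X | Q | E | remark | time |
|---|---|---|---|---|---|
| Saturday's | 10 mM | 2 equiv | 7.5 mol% | run made earlier |  |
| Sunday's | 10 mM | 2 equiv | 11 mol% | run made earlier |  |
| flask | 10 mM | 2.00 equiv | 15 mol% |  | 2.5 d |

| run | time / h | X / % | D / % |
|---|---|---|---|
| Saturday's | 4.00 | 88 | 9 |
| Saturday's | 6.00 | 84 | 16 |
| Saturday's | 8.00 | 78 | 22 |
| Saturday's | 15.0 | 60 | 37 |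
| Saturday's | 20.0 | 54 | 38 |
| Saturday's | 30.0 | 43 | 52 |
| Saturday's | 50.0 | 28 | 60 |
| Sunday's | 2.50 | 91 | 8 |
| Sunday's | 8.00 | 67 | 25 |
| Sunday's | 15.0 | 51 | 44 |
| Sunday's | 20.0 | 39 | 55 |
| Sunday's | 30.0 | 25 | 59 |
| Sunday's | 40.0 | 17 | 66 |
| Sunday's | 50.0 | 11 | 74 |

(readings scatter by 2 percentage points)

1. amount of X in percent of the X charged, at 3.0 h, 15 h and 2.5 d

*What do you carry from the runs to the new flask?* I carry k′, a pseudo-first-order constant: the logarithm of charged X over X left, divided by the time, then multiplied by the flask's loading over the run's, so that each run speaks for E at 15 mol%. Sunday's end reading gives 0.0602 /h, the loading-scaled decay constant.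

*And if it holds?* Then the flask keeps 83.5 % of its X at 3.0 h, 40.5 % at 15 h and 2.70 % at 2.5 d.

*Does it hold, though?* On Saturday's run it drifts, since the same reckoning gives 0.0681 /h at 15.0 h but 0.0509 /h at 50.0 h, each reading carrying a scatter of 2 percentage points. With the later value the flask would keep 4.71 % at 2.5 d, so my end figure is a span from 2.70 % to 4.71 %.

The forecast reads “a nearly first-order decay in X” and gives 83 %, 40 % and 3.5 %, its last figure a single value inside my span.

    X + E → Z (k = 1.02 /M/min)
    J → E + D (k = 0.0405 /min)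
    J + D → G (k = 0.777 /M/min)
    Q + Z → J (k = 2.12 /M/min)

The flask gives 81.8 %, 38.5 % and 3.80 %, so the forecast stands within its margin. Reckoned for this flask, k′ is 0.0636 /h up to 15 h and 0.0545 /h up to 2.5 d. The half-life of Z by its reaction with Q alone, other concentrations as charged, is 0.27 h, far shorter than the 0.423 d by which half of the turnover of X + E is done, while E goes from 69.7 % at 0.250 d to 50.9 % at 2.50 d, when G holds 47.7 % of the catalyst.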